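**Retrosynthetic overview**
- No ring is built: the furan is bought as 3-bromofuran and attached late by hydroboration/B-alkyl Suzuki coupling on an allyl arm; the oxazolidinone ring belongs to the auxiliary.
- The (Z)-trisubstituted acrylate is not made by carbonyl olefination. It is set on a 2-ynoate by syn-hydrostannation (H to Cβ, Sn to Cα), Sn-to-I exchange and an alkyl Negishi coupling that brings in the homoprenyl group.
- The ynoate carbon comes from a terminal alkyne and methyl chloroformate. The C2 stereocentre comes from one Evans allylation of an N-(hex-5-ynoyl)oxazolidinone, whose allyl and butynyl arms become the two three-carbon arms.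
- The auxiliary is the only carboxyl protection and is removed last with LiOOH, leaving the methyl ester.

Assumption: the target is the (2R,5Z) isomer as read from the SMILES, and all numbered starting materials are catalogue compounds.

**Route**

Step 1
Reactants: 1 hex-5-ynoic acid; 2 (R)-4-benzyloxazolidin-2-one
Product: 4 (R)-4-benzyl-3-(hex-5-ynoyl)oxazolidin-2-one, via hex-5-ynoic pivalic anhydride 3 (not isolated)
Conditions: t-BuCOCl, Et3N, THF, −20 °C; then LiCl, 2, −20 °C → rt
Reagents that add atoms: none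
Why: Mixed-anhydride N-acylation of the oxazolidinone (LiCl/Et3N variant), in which the hindered pivaloyl carbonyl does not compete and no stereocentre is involved.

Step 2
Reactants: 4 (R)-4-benzyl-3-(hex-5-ynoyl)oxazolidin-2-one; 5 allyl iodide
Product: 7 (R)-4-benzyl-3-[(S)-2-allylhex-5-ynoyl]oxazolidin-2-one, via sodium Z-enolate 6 (not isolated)
Conditions: NaN(SiMe3)2 (1.05 equiv), THF, −78 °C; then 5 (3 equiv), −78 → −45 °C
Reagents that add atoms: none
Why: Evans asymmetric alkylation, in which the chelated Z-enolate is allylated on the face opposite the C4 benzyl group, so the (R)-auxiliary gives the (S)-2-allyl centre (expected dr ≥ 95:5, minor isomer removed by chromatography) that becomes 2R in the target once the arm priorities change.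

Step 3
Reactants: 7 (R)-4-benzyl-3-[(S)-2-allylhex-5-ynoyl]oxazolidin-2-one; 8 methyl chloroformate
Product: 9 methyl (S)-6-[(R)-4-benzyl-2-oxooxazolidine-3-carbonyl]non-8-en-2-ynoate
Conditions: 8 (2 equiv), PdCl2(PPh3)2 (3 mol %), CuI (5 mol %), 1,2,2,6,6-pentamethylpiperidine, CH2Cl2, rt, Ar
Reagents that add atoms: none
Why: Acyl-Sonogashira-type alkoxycarbonylation, in which zerovalent palladium inserts into the C–Cl bond of the chloroformate and the copper acetylide transfers the alkynyl group, under amine-base conditions too mild to enolise the hindered imide or touch the alkene.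

Step 4
Reactants: 9 methyl (S)-6-[(R)-4-benzyl-2-oxooxazolidine-3-carbonyl]non-8-en-2-ynoate
Product: 11 methyl (S,E)-6-[(R)-4-benzyl-2-oxooxazolidine-3-carbonyl]-2-iodonona-2,8-dienoate, via E-configured α-tributylstannyl enoate 10 (not isolated)
Conditions: Bu3SnH (1.2 equiv, slow addition), Pd(PPh3)4 (3 mol %), THF, 0 °C → rt; then I2 (1.1 equiv), CH2Cl2, −78 → 0 °C
Reagents that add atoms: iodine, II
Why: Palladium-catalysed syn-hydrostannation of a 2-ynoate puts H on Cβ and Sn on Cα from the same face, so the ester ends up cis to the chain, and iododestannylation then proceeds with retention, which fixes the alkene geometry here.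

Step 5
Reactants: 11 methyl (S,E)-6-[(R)-4-benzyl-2-oxooxazolidine-3-carbonyl]-2-iodonona-2,8-dienoate; 12 5-bromo-2-methylpent-2-ene
Product: 14 methyl (S,Z)-6-[(R)-4-benzyl-2-oxooxazolidine-3-carbonyl]-2-(4-methylpent-3-en-1-yl)nona-2,8-dienoate, via (4-methylpent-3-en-1-yl)zinc bromide 13 (not isolated)
Conditions: 12, Zn dust, I2 (5 mol %), DMA, 80 °C; then 11, PdCl2(dppf) (5 mol %), THF, 25 → 40 °C
Reagents that add atoms: none
Why: Negishi C(sp2)–C(sp3) coupling, in which oxidative addition, transmetalation and reductive elimination all retain the alkenyl geometry, turning the E-iodide into the Z-acrylate, while the bidentate ligand suppresses β-hydride elimination and the trans arrangement of Pd and tether rules out Heck cyclisation onto the allyl group.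

Step 6
Reactants: 14 methyl (S,Z)-6-[(R)-4-benzyl-2-oxooxazolidine-3-carbonyl]-2-(4-methylpent-3-en-1-yl)nona-2,8-dienoate; 15 3-bromofuran
Product: 17 methyl (R,Z)-6-[(R)-4-benzyl-2-oxooxazolidine-3-carbonyl]-9-(furan-3-yl)-2-(4-methylpent-3-en-1-yl)non-2-enoate, via B-alkyl-9-BBN adduct 16 (not isolated)
Conditions: 9-BBN (1.3 equiv), THF, 0 °C → rt; then 15, PdCl2(dppf) (5 mol %), AsPh3, Cs2CO3, DMF/H2O, rt
Reagents that add atoms: none
Why: 9-BBN hydroborates only the monosubstituted terminal alkene (anti-Markovnikov), and the primary alkylborane then undergoes B-alkyl Suzuki–Miyaura coupling with the heteroaryl bromide without touching the stereocentre or the alkene geometry (the descriptor changes from S to R only because the arm priorities change).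

Step 7
Reactants: 17 methyl (R,Z)-6-[(R)-4-benzyl-2-oxooxazolidine-3-carbonyl]-9-(furan-3-yl)-2-(4-methylpent-3-en-1-yl)non-2-enoate
Product: 19 (R,Z)-2-[3-(furan-3-yl)propyl]-6-(methoxycarbonyl)-10-methylundeca-5,9-dienoic acid, via lithium peroxycarboxylate 18 (not isolated)
Conditions: LiOH (2 equiv), 30% H2O2 (4 equiv), THF/H2O 3:1, 0 °C; Na2SO3 (aq); then 1 M HCl to pH 3
Reagents that add atoms: hydrogen peroxide, OO
Why: Evans LiOOH imide cleavage, in which hydroperoxide attacks the exocyclic imide carbonyl much faster than the hindered conjugated methyl ester, sulfite reduces the peracid salt, and the α-centre is not epimerised at 0 °C.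

**Compound list**

1 | hex-5-ynoic acid | C#CCCCC(=O)O | starting material
2 | (R)-4-benzyloxazolidin-2-one | O=C1N[C@H](Cc2ccccc2)CO1 | starting material
3 | hex-5-ynoic pivalic anhydride | C#CCCCC(=O)OC(=O)C(C)(C)C | intermediate
4 | (R)-4-benzyl-3-(hex-5-ynoyl)oxazolidin-2-one | C#CCCCC(=O)N1[C@H](Cc2ccccc2)COC1=O | intermediate
5 | allyl iodide (3-iodoprop-1-ene) | C=CCI | starting material
6 | sodium (Z)-enolate of 4 | [Na+].[O-]/C(=C\CCC#C)N1[C@H](Cc2ccccc2)COC1=O | intermediate
7 | (R)-4-benzyl-3-[(S)-2-allylhex-5-ynoyl]oxazolidin-2-one | C=CC[C@H](CCC#C)C(=O)N1[C@H](Cc2ccccc2)COC1=O | intermediate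
8 | methyl chloroformate | COC(=O)Cl | starting material
9 | methyl (S)-6-[(R)-4-benzyl-2-oxooxazolidine-3-carbonyl]non-8-en-2-ynoate | COC(=O)C#CCC[C@@H](CC=C)C(=O)N1[C@H](Cc2ccccc2)COC1=O | intermediate
10 | methyl (S,E)-6-[(R)-4-benzyl-2-oxooxazolidine-3-carbonyl]-2-(tributylstannyl)nona-2,8-dienoate | COC(=O)/C(=C\CC[C@@H](CC=C)C(=O)N1[C@H](Cc2ccccc2)COC1=O)[Sn](CCCC)(CCCC)CCCC | intermediate
11 | methyl (S,E)-6-[(R)-4-benzyl-2-oxooxazolidine-3-carbonyl]-2-iodonona-2,8-dienoate | COC(=O)/C(I)=C\CC[C@@H](CC=C)C(=O)N1[C@H](Cc2ccccc2)COC1=O | intermediate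
12 | 5-bromo-2-methylpent-2-ene | CC(C)=CCCBr | starting material
13 | (4-methylpent-3-en-1-yl)zinc bromide | CC(C)=CCC[Zn]Br | intermediate
14 | methyl (S,Z)-6-[(R)-4-benzyl-2-oxooxazolidine-3-carbonyl]-2-(4-methylpent-3-en-1-yl)nona-2,8-dienoate | COC(=O)/C(=C\CC[C@@H](CC=C)C(=O)N1[C@H](Cc2ccccc2)COC1=O)CCC=C(C)C | intermediate
15 | 3-bromofuran | Brc1ccoc1 | starting material
16 | methyl (R,Z)-6-[(R)-4-benzyl-2-oxooxazolidine-3-carbonyl]-9-(9-borabicyclo[3.3.1]nonan-9-yl)-2-(4-methylpent-3-en-1-yl)non-2-enoate | COC(=O)/C(=C\CC[C@@H](CCCB1C2CCCC1CCC2)C(=O)N1[C@H](Cc2ccccc2)COC1=O)CCC=C(C)C | intermediate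
17 | methyl (R,Z)-6-[(R)-4-benzyl-2-oxooxazolidine-3-carbonyl]-9-(furan-3-yl)-2-(4-methylpent-3-en-1-yl)non-2-enoate | COC(=O)/C(=C\CC[C@@H](CCCc1ccoc1)C(=O)N1[C@H](Cc2ccccc2)COC1=O)CCC=C(C)C | intermediate
18 | lithium (R,Z)-2-[3-(furan-3-yl)propyl]-6-(methoxycarbonyl)-10-methylundeca-5,9-dieneperoxoate | COC(=O)/C(=C\CC[C@@H](CCCc1ccoc1)C(=O)O[O-])CCC=C(C)C.[Li+] | intermediate
19 | (R,Z)-2-[3-(furan-3-yl)propyl]-6-(methoxycarbonyl)-10-methylundeca-5,9-dienoic acid | COC(=O)/C(=C\CC[C@@H](CCCc1ccoc1)C(=O)O)CCC=C(C)C | target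

**Step count and risks**

Total step count: 7 (the organozinc 13 is made and consumed inside step 5). Longest linear sequence: 7 steps, from 1 to 19.

The three steps most likely to fail, each with one fallback:

Step 3. The chloroformate coupling may stall on an aliphatic alkyne, through amine-induced loss of the chloroformate or Glaser dimerisation. The fallback sets out from 7 and comes back at 9. It replaces coupling with an electrophilic C1 unit by C–H carboxylation with CO2. Compound 7 is stirred with AgI (2 mol %) and Cs2CO3 under a CO2 balloon in DMF at 40 °C to give caesium (S)-6-[(R)-4-benzyl-2-oxooxazolidine-3-carbonyl]non-8-en-2-ynoate F1. MeI is then added to the same pot at rt to alkylate the carboxylate and deliver 9. The extra risk is slow base-induced epimerisation of the imide, so the temperature is kept low.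

Step 5. The alkyl–alkenyl Negishi coupling on the α-iodoacrylate may give reduction through β-hydride elimination, or partial loss of alkene geometry. The fallback sets out from 11 and comes back at 14. It swaps the organozinc for an organoborane with base-activated transmetalation. 4-Methylpenta-1,3-diene (CC(C)=CC=C, purchased, slight excess) is hydroborated at its monosubstituted terminus with 9-BBN in THF to give 9-(4-methylpent-3-en-1-yl)-9-borabicyclo[3.3.1]nonane F2. F2 is coupled with 11 under B-alkyl Suzuki–Miyaura conditions of the kind established for α-iodo enones (PdCl2(dppf), AsPh3, Cs2CO3, DMF/THF/H2O, rt) to give 14. The excess diene ensures that no free 9-BBN reaches the allyl group of 11.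

Step 7. LiOOH may partly saponify the methyl ester, or oxidise the furan or the electron-rich alkene. The fallback sets out from 17 and comes back at 19. It removes the auxiliary reductively and re-oxidises. LiBH4 (1.1 equiv) with 1 equiv H2O in Et2O at 0 °C cleaves only the imide and gives methyl (R,Z)-9-(furan-3-yl)-6-(hydroxymethyl)-2-(4-methylpent-3-en-1-yl)non-2-enoate F3. Dess–Martin periodinane with NaHCO3 in CH2Cl2 at 0 °C gives methyl (R,Z)-6-formyl-9-(furan-3-yl)-2-(4-methylpent-3-en-1-yl)non-2-enoate F4, which is used at once to avoid α-epimerisation. Pinnick oxidation (NaClO2, NaH2PO4, large excess of 2-methylbut-2-ene, t-BuOH/H2O, 0 °C) then gives 19.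

Further compounds
F1 | step 3 | caesium (S)-6-[(R)-4-benzyl-2-oxooxazolidine-3-carbonyl]non-8-en-2-ynoate | [Cs+].[O-]C(=O)C#CCC[C@@H](CC=C)C(=O)N1[C@H](Cc2ccccc2)COC1=O
F2 | step 5 | 9-(4-methylpent-3-en-1-yl)-9-borabicyclo[3.3.1]nonane | CC(C)=CCCB1C2CCCC1CCC2
F3 | step 7 | methyl (R,Z)-9-(furan-3-yl)-6-(hydroxymethyl)-2-(4-methylpent-3-en-1-yl)non-2-enoate | COC(=O)/C(=C\CC[C@@H](CCCc1ccoc1)CO)CCC=C(C)C
F4 | step 7 | methyl (R,Z)-6-formyl-9-(furan-3-yl)-2-(4-methylpent-3-en-1-yl)non-2-enoate | COC(=O)/C(=C\CC[C@@H](CCCc1ccoc1)C=O)CCC=C(C)C
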